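3 questions stand for this flask, and we answer them with one count of sites.

| flask | starting material | partner | remark | time |
|---|---|---|---|---|
| epsilon | 0.020 M | 0.015 M | run made earlier |  |
| flask | 0.010 M | 0.0150 M |  | 8.0 h |

epsilon run (percent of the starting material charged)

| time / min | starting material / % | single product / % | bis adduct / % |
|---|---|---|---|
| 4.00 | 72.7 | 17.6 | 1.8 |
| 8.00 | 60.1 | 24.1 | 4.9 |
| 20.0 | 49.5 | 27.8 | 9.1 |
| 50.0 | 47.1 | 29.5 | 10.1 |

(readings scatter by 0.5 percentage points)

1. how much of the starting material has reacted by 8.0 h
2. how much single product there is at 8.0 h, in percent of the starting material charged
3. how much bis adduct there is at 8.0 h, in percent of the starting material charged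



Our zero of the scale is the statistical case: we take starting material to carry 2 equal sites, so that the free-site fraction is the root of the starting material left, and bis adduct is the square of the taken fraction. At the last epsilon reading the free fraction is 0.686, which gives 9.86% bis adduct against 10.1% read. Assuming the stall means [partner] has run down, the sites took 0.0125 M of 0.015 M, and 0.00245 M went elsewhere. The leak constant, partner lost per unit fall in the logarithm of free sites, a selectivity factor in concentration units, is 0.00651 M.

Turned round: on this statistical count, for starting material to be gone in this flask the sites, 0.0200 M of them, must fill, but this flask charges 0.0150 M of partner, 0.00500 M short before any leak. With a free fraction of 0.5 the leak is 0.00451 M, which leaves a free fraction 0.476; repeating gives 0.492, and we take their mean, 0.484. Our reckoning is then a leak of 0.00473 M, conversion 76.6%, bis adduct 26.6%, and single product 34.4%, keeping its epsilon share of singly reacted molecules.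

The forecast, “I favour exhaustion”, gives conversion 80%, single product 27% and bis adduct 31%, higher than ours on bis adduct and lower on single product.

    starting material + partner → single product + by-product (k = 0.0880 M⁻¹ s⁻¹)
    starting material + partner → other mono adduct + by-product (k = 0.0350 M⁻¹ s⁻¹)
    partner + single product → bis adduct + by-product (k = 0.0800 M⁻¹ s⁻¹)
    partner + other mono adduct → bis adduct + by-product (k = 0.0170 M⁻¹ s⁻¹)
    partner → decomposed reagent (k = 4.10 × 10⁻⁴ s⁻¹)

The flask gives conversion 76.4%, single product 31.7% and bis adduct 25.4%. In this flask the half-life of partner by decomposition alone, 0.47 h, is close to the 0.409 h that the conversion takes to come near its final value, and at 8.00 h partner, the limiting reagent, stands at 0% with 0.00481 M of decomposed reagent, against our leak of 0.00473 M. In the neighbouring flask with 0.025 M of partner, 5.07% starting material remains, so the leak constant gives 0.00971 M, and that flask holds 0.00994 M of decomposed reagent.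

The earlier runs and the new flask are calculated with constants of no real substance, noise included.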